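Readings and results come from a simulation with constants of no real substance; the scatter is artificial.

The leftover to watch is J: if the proposed steps hold, each G formed takes one J away, so what remains of J counts the turnovers of that path, and the rate of G per D sinks with it while that of Q per D stays.

| setting | ochre | grey | teal | violet | dawn | noon |
|---|---|---|---|---|---|---|
| X | 17 mM | 17 mM | 17 mM | 17 mM | 17 mM | 17 mM |
| Z | 68 mM | 68 mM | 68 mM | 140 mM | 68.0 mM | 250 mM |
| J | 12 mM | 22 mM | 24 mM | 17 mM | 17.0 mM | 25.0 mM |
| remark | run made earlier | run made earlier | run made earlier | run made earlier |  |  |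
| time |  |  |  |  | 3.0 min | 1.5 min |

| run | time / s | Q / % | G / % |
|---|---|---|---|
| ochre | 25.0 | 1.3 | 0.9 |
| ochre | 50.0 | 4.1 | 5.7 |
| ochre | 80.0 | 10.5 | 10.6 |
| ochre | 90.0 | 11.9 | 12.5 |
| ochre | 120 | 15.2 | 16.5 |
| grey | 12.0 | 0.9 | 0.6 |
| grey | 30.0 | 3.2 | 4.5 |
| grey | 60.0 | 5.2 | 13.3 |
| grey | 90.0 | 9.9 | 20.7 |
| grey | 120 | 14.0 | 27.3 |
| teal | 10.0 | 0.4 | 0.2 |
| teal | 20.0 | 0.9 | 1.7 |
| teal | 40.0 | 4.4 | 7.4 |
| teal | 60.0 | 6.4 | 14.2 |
| teal | 120 | 14.6 | 30.4 |
| violet | 10.0 | 0.8 | 0.9 |
| violet | 20.0 | 3.0 | 2.7 |
| violet | 40.0 | 5.9 | 8.3 |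
| violet | 60.0 | 11.5 | 14.1 |
| violet | 120 | 23.8 | 27.0 |

(standard deviation of a reading: 0.5 percentage points)

- percentages count the X that a species holds: one E or L counts as two
- what was read earlier has a scatter of 0.5 percentage points, one standard deviation
- steps that have been proposed: X + Z -> D; D -> Q; D + J -> G; X + Q -> E; 2 X -> L

1. which of the two ends with the higher share of Q in all that became Q or G or E ("neither" if they lie within 2 percentage points) (dawn / noon / neither)
2. share of Q in all that became Q or G or E, dawn
3. share of Q in all that became Q or G or E, noon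

With J taken midway through violet's run, its last reading gives 13.0 mM, the amount of J at which D gives Q and G equally fast, a selectivity factor written as a concentration. Grey, with less Z and more J, reads lower at 10.1 mM; ochre, at grey's Z with less J, reads 9.76 mM, so you may take that gap as Q lost to E. On that reading, G starts 1.31 times as fast as Q in dawn and 1.93 times as fast in noon. Suppose both flasks end near teal's last G, 30.4%. Mean J is then 14.4 mM in dawn and 22.4 mM in noon, slowing that path by factors 0.848 and 0.897. Dawn has grey's Z, so it keeps grey's reading and suffers the gap, each Q lost counting as two in E, giving a share of 33.4%. Noon has more Z than violet, so you allow it no further loss and get 36.6%, which puts noon ahead.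

The forecast differs, giving 39% for dawn and 34% for noon, and says “dawn is probably higher”. The flask gives 35.6% for dawn and 36.2% for noon, so the answer is neither.

    X + Z → D (k = 0.340 /M/s)
    D → Q (k = 0.00390 /s)
    D + J → G (k = 0.290 /M/s)
    X + Q → E (k = 1.70 /M/s)
    2 X → L (k = 0.0440 /M/s)

Carry 13.0 mM to the neighbour, dawn read at 5.0 min, where G stands at 38.4% and E at 12.1%. Mean J is then 13.7 mM, so Q made per G is 0.944. Taking off the Q held in E leaves 30.2%, against 32.3% in that flask, and a share of 37.4%, against the neighbour's 39.0%.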